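## Analysis of the target

Target 27 (CNP0141952.4) is a germacranolide: a ten-membered carbocycle (C1–C10) fused across C6–C7 to an α-methylene-γ-butyrolactone (O–C6, C7–C11, C11=C13, C12=O). The carbocycle holds one double bond, C1=C10, which is cis inside the ring and (E) by the sequence rule because C10 carries the methyl ester C14. C4 carries the hydroxymethyl group C15 and the C8 oxygen carries an (R)-2-methylbutanoyl group. Four ring stereocentres must be set, C4 (S), C6 (R), C7 (S) and C8 (R); the acyl α-carbon (R) can be bought. C6, C7 and C8 are contiguous: H6 and H7 are trans on the lactone, and C11 on C7 and the oxygen on C8 stand as the two ends of an anti addition across an (E)-C7=C8 bond. C4 is separated from this triad by the C5 methylene and needs its own control. The sensitive groups are the α-methylene lactone (a Michael acceptor that should appear last), three different ester-type carbonyls that rule out late hydrolysis, the epimerisable acyl α-carbon and the enoate geometry. The strategy rests on the fact that the C6 oxygen, the C7–C11 bond and the C8 oxygen all surround the C7–C8 bond. An ester on the C6 oxygen can deliver C11 as a carbene to a C7=C8 alkene, and the extra C8–C11 bond of the resulting cyclopropane is where the C8 oxygen enters with inversion.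

## Retrosynthetic reasoning

**C11=C13 and protecting groups (27 ⇒ 25 ⇒ 24).** The exocyclic methylene is removed first. A carboxyl group on C11 allows a decarboxylative Mannich methylenation as the last step, and it is also the second acceptor that the cyclopropane chemistry needs. In 24 that acid is a tert-butyl ester and the C15 alcohol a silyl ether; one acid treatment removes both while the methyl ester, the lactone and the C8 ester stay.

**C1–C2 (24 ⇒ 22).** The ten-membered ring is opened at the only ring bond that joins an sp2 to an sp3 carbon with no stereocentre or heteroatom next to it. It is made by hydroboration of a C4 vinyl group and palladium-catalysed B-alkyl coupling to a C1 iodide. Both termini are inert in the earlier steps, and the coupling carries the iodoalkene geometry into C1=C10. Cutting C9–C10 or C5–C6 would put a reactive centre beside the C8 or C6 oxygen.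

**C8–O (22 ⇒ 20 + 21).** In 20 the C8 oxygen is replaced by a bond from C8 to C11, a cyclopropane activated by the lactone and ester carbonyls on C11. The forward step must open it at C8, not C7, with inversion. The gain is that C8 needs no separate oxygenation and that the C7/C8 relation follows from alkene geometry.

**C7–C11 and C8–C11 together (20 ⇒ 19).** This is the key disconnection, an intramolecular carbene (2+1) addition. It reduces two rings and three stereocentres to one allylic ester stereocentre (C6) and an (E)-alkene. The forward step must choose the allylic alkene over the C4 vinyl group and the iodoenoate, and the alkene face that puts H6 and H7 trans.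

**Diazo group and ester (19 ⇒ 18 ⇒ 16 + 17).** Diazo transfer and esterification. A malonate is preferred to an acetate because the second carbonyl tempers the carbene, activates the cyclopropane and later leaves as CO2.

**C6–C7 (16 ⇒ 9 + 13).** A catalytic asymmetric addition of an (E)-alkenylzinc reagent, made by hydroboration of the terminal alkyne of 13, to aldehyde 9. One step forms the bond, the (E)-alkene and the C6 centre under reagent control, and it tolerates the ester and iodoalkene of 13. Routes through a C6 enone were set aside because the enone or its C8 aldehyde precursor has a C9 methylene between two unsaturated systems and would isomerise under base. Cross-metathesis was excluded because a C6 vinyl group would ring-close onto the C4 vinyl group.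

**The iodoalkene (13 ⇒ 12 ⇒ 11 ⇒ 10).** A C10=C1 unit with iodine cis to C9 is the geometry delivered by decarboxylative elimination of a (diiodomethyl)malonate, so C1 is added to the propargylmalonate 10 as a CHI2 group. Building this arm from a 2-(halomethyl)acrylate was rejected: a carbon nucleophile would attack such an allylic halide in the SN2′ sense at the iodine-bearing carbon, and a plain acrylate cannot be iodinated at C1 selectively afterwards.

**C4 (9 ⇒ 8 ⇒ 7 ⇒ 6 ⇒ 4 + 5; 4 ⇒ 1 + 2).** C4 is α to C15. With C15 as an imide carbonyl, the vinyl group comes from the butenoyl chain of 2 and C5–C6 from bromoacetate 5, so an auxiliary-controlled enolate alkylation sets C4. C15 is then reduced and silylated, and C6 is taken to the aldehyde.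

## Alternatives that were turned down

**Alternative 1:** The carbocycle is cut at C3–C4 by a retro Ireland–Claisen step to the ten-membered lactone A1. In A1, C15 is the lactone carbonyl bound to the C1 oxygen and C1 carries a vinyl group (C2=C3); the C1 configuration, erased in the step, is left open.
- Forward key step: the silyl ketene acetal of A1 rearranges, forming C3–C4, breaking O–C1 and giving the carbocyclic acid A2 with a cis C1=C2 alkene.
- For: a macrolactonisation replaces a medium-ring C–C closure, the sigmatropic transition state relays C1 to C4, and the γ-lactone and the C8 oxygen are already in place. On ring formation this is at least as strong as the chosen route.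
- Against: A2 is not at the oxidation pattern of 27. C15 is an acid that must become CH2OH and C14 is a protected alcohol that must become the methyl ester. The alkene sits at C1=C2 and must be moved to C1=C10 with control of geometry, which discards the C10 centre built into A1. A1 has two enolisable carbonyls, and the γ-lactone methylene C11 competes with C4 for the base. The methylene group and the C8 acyl group still have to be introduced.
- Comparison: about eight operations follow the key step, against four in the chosen route. The chosen strategy has every carbon at its final oxidation level when the ring closes and gets the C6–C8 triad from one stereospecific event.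

**Alternative 2:** C9–C10 is cut to the open-chain α-iodoenoate A3, in which C9 carries one extra carboxyl carbon as an N-acyloxyphthalimide.
- Forward key step: cathodic reduction with a nickel catalyst. The alkenylnickel species from the C10–I bond captures the primary C9 radical set free by decarboxylation and gives A4, the 15-O-silyl ether of 27.
- For: it is the most convergent ending. A4 is one deprotection from 27, the methylene lactone and both esters are already present, and the conditions are neutral. On endgame length it is clearly stronger than the chosen route.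
- Against: the C9 radical is β to the C8 acyloxy group, so a 1,2-acyloxy shift and, after capture by nickel, β-acyloxy elimination are open. The methylene lactone and the enoate are radical acceptors, and the former is reducible at the cathode. Closing a ten-membered ring by radical capture competes with hydrogen abstraction and intermolecular addition. The strategy also says nothing about the C6–C8 triad, which would have to be built on the open chain of A3.
- Comparison: the chosen strategy builds that triad stereospecifically and closes the ring by a two-electron coupling at C1–C2, away from the oxygenated carbons and before the Michael acceptor exists.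

**Alternative 3:** The ring is opened at C5–C6, treated as a latent C5=C6 alkene, and the lactone C6–O bond is cut as well, leading to the acyclic acid A5 with vinyl groups on C4 and C7.
- Forward key step: ring-closing metathesis with a second-generation Hoveyda–Grubbs catalyst joins the two vinyl groups to the cis,cis-cyclodeca-1,6-diene A6; the acrylic acid is then to lactonise onto C6.
- For: metathesis of two monosubstituted alkenes at an unfunctionalised position is the best-precedented way to a ten-membered carbocycle, the cis alkene is the natural outcome, and the methylene group is present from the start. On ring closure and on avoiding a late methylenation it is stronger than the chosen route.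
- Against: going from A6 to 27 needs a net hydro-acyloxylation of an unactivated cis alkene with C6 (not C5) regiochemistry and trans fusion, in the presence of two Michael acceptors and a 1,6-diene prone to transannular reactions under acid. Halolactonisation and reduction would add steps and a radical beside the acceptors. C7 in A5 is doubly allylic and easily isomerised, and the anti C7/C8 relation must be set on an open chain.
- Comparison: the chosen strategy has the C6 oxygen as a defined centre from the start and sets C7 and C8 together from one alkene.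

Key step: step 12

Remark on the chemistry (assumption): the ring numbering C1–C15 of 27 is used for all intermediates, and the configuration at C11 of 22–26 is left open because C11 becomes trigonal in the last step.

## Route

Step 1
Reactants: 1 (4R)-4-benzyl-1,3-oxazolidin-2-one; 2 but-3-enoic acid
Product: 4 (4R)-4-benzyl-3-(but-3-enoyl)-1,3-oxazolidin-2-one, via but-3-enoic pivalic anhydride 3 (not isolated)
Conditions: 2, PivCl, Et3N, THF, −78 → 0 °C; then lithium salt of 1 (n-BuLi, THF, −78 °C), −78 → 0 °C
Reagents that add atoms: none
Why: N-acylation of the lithiated oxazolidinone by a mixed pivalic anhydride; the low temperature and the absence of free amine at the acylation stage keep the β,γ-alkene from moving into conjugation.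

Step 2
Reactants: 4 (4R)-4-benzyl-3-(but-3-enoyl)-1,3-oxazolidin-2-one; 5 tert-butyl bromoacetate
Product: 6 tert-butyl (3R)-3-[(4R)-4-benzyl-2-oxo-1,3-oxazolidine-3-carbonyl]pent-4-enoate
Conditions: NaN(SiMe3)2, THF, −78 °C; 5, −78 → −45 °C; AcOH quench
Reagents that add atoms: none
Why: Evans alkylation: the chelated (Z)-sodium dienolate reacts at its α-carbon on the face opposite the benzyl group, which with the (R)-auxiliary sets C4 (3R in 6); the cold acidic quench avoids re-enolisation of the doubly activated α-hydrogen.

Step 3
Reactants: 6 tert-butyl (3R)-3-[(4R)-4-benzyl-2-oxo-1,3-oxazolidine-3-carbonyl]pent-4-enoate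
Product: 7 tert-butyl (3R)-3-(hydroxymethyl)pent-4-enoate
Conditions: LiBH4, MeOH (1 equiv), Et2O, 0 °C
Reagents that add atoms: none
Why: LiBH4 reduces the activated imide carbonyl much faster than the hindered tert-butyl ester and releases the C15 alcohol and the auxiliary; after this step C4 is no longer α to a carbonyl and cannot epimerise.

Step 4
Reactants: 7 tert-butyl (3R)-3-(hydroxymethyl)pent-4-enoate
Product: 8 tert-butyl (3R)-3-{[tert-butyl(dimethyl)silyl]oxymethyl}pent-4-enoate
Conditions: TBSCl, imidazole, CH2Cl2, 0 °C → rt
Reagents that add atoms: tert-butyldimethylsilyl chloride, CC(C)(C)[Si](C)(C)Cl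
Why: Standard silylation of a primary alcohol; it also removes the risk of lactonisation onto the ester.

Step 5
Reactants: 8 tert-butyl (3R)-3-{[tert-butyl(dimethyl)silyl]oxymethyl}pent-4-enoate
Product: 9 (3R)-3-{[tert-butyl(dimethyl)silyl]oxymethyl}pent-4-enal
Conditions: i-Bu2AlH (1.1 equiv), CH2Cl2, −78 °C; aq. KNa tartrate
Reagents that add atoms: none
Why: Partial ester reduction with i-Bu2AlH at −78 °C stops at the tetrahedral aluminate, which gives the aldehyde on work-up; the β-stereocentre is not enolisable.

Step 6
Reactants: 10 diethyl 2-(prop-2-yn-1-yl)propanedioate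
Product: 11 diethyl 2-(diiodomethyl)-2-(prop-2-yn-1-yl)propanedioate
Conditions: NaH (1.1 equiv), Et2O, reflux; CHI3, reflux
Reagents that add atoms: iodoform, IC(I)I
Why: The malonate anion is alkylated by diiodocarbene generated from iodoform (the established iodoform route to diiodomethyl malonates); one equivalent of NaH removes only the malonate hydrogen, not the alkyne hydrogen.

Step 7
Reactants: 11 diethyl 2-(diiodomethyl)-2-(prop-2-yn-1-yl)propanedioate
Product: 12 (2E)-2-(iodomethylidene)pent-4-ynoic acid
Conditions: KOH, EtOH/H2O (3:1), reflux; aq. HCl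
Reagents that add atoms: potassium hydroxide, [K+].[OH-]
Why: Saponification followed by decarboxylative anti elimination of iodide is the known way to (E)-2-alkyl-3-iodoacrylic acids; the iodine ends trans to the remaining carboxyl group and therefore cis to C9, the geometry needed later at C1=C10.

Step 8
Reactants: 12 (2E)-2-(iodomethylidene)pent-4-ynoic acid
Product: 13 methyl (2E)-2-(iodomethylidene)pent-4-ynoate
Conditions: MeI, K2CO3, DMF, 0 °C → rt
Reagents that add atoms: iodomethane, CI
Why: O-alkylation of the carboxylate under mild base; K2CO3 deprotonates no isomerisable position.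

Step 9
Reactants: 13 methyl (2E)-2-(iodomethylidene)pent-4-ynoate; 9 (3R)-3-{[tert-butyl(dimethyl)silyl]oxymethyl}pent-4-enal
Product: 16 methyl (2E,4E,6R,8R)-8-{[tert-butyl(dimethyl)silyl]oxymethyl}-6-hydroxy-2-(iodomethylidene)deca-4,9-dienoate, via alkenyldicyclohexylborane 14 (not isolated), via alkenyl(methyl)zinc reagent 15 (not isolated)
Conditions: 13, (c-C6H11)2BH (from BH3·SMe2, cyclohexene), toluene, 0 °C → rt; Me2Zn, −78 °C; (2S)-(−)-3-exo-(morpholino)isoborneol (5 mol %), then 9, −20 → 0 °C; aq. NH4Cl
Reagents that add atoms: none
Why: Oppolzer-type sequence: syn hydroboration of the terminal alkyne gives the (E)-alkenylborane, boron–zinc exchange gives the alkenylzinc, and the amino alcohol–zinc complex transfers the alkenyl group to the Si face of the aldehyde, which sets C6 as R and fixes the (E)-C7=C8 alkene. The borane is consumed before 9 is added, so the C4 vinyl group is untouched, and the C6 epimer would be a separable diastereomer.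

Step 10
Reactants: 16 methyl (2E,4E,6R,8R)-8-{[tert-butyl(dimethyl)silyl]oxymethyl}-6-hydroxy-2-(iodomethylidene)deca-4,9-dienoate; 17 3-tert-butoxy-3-oxopropanoic acid
Product: 18 tert-butyl (3R,5R,6E,9E)-3-{[tert-butyl(dimethyl)silyl]oxymethyl}-10-iodo-9-(methoxycarbonyl)deca-1,6,9-trien-5-yl propanedioate
Conditions: 17, DCC, DMAP (cat.), CH2Cl2, 0 °C → rt
Reagents that add atoms: none
Why: Steglich esterification of a secondary allylic alcohol with a malonic half-ester; no stereocentre is touched.

Step 11
Reactants: 18 tert-butyl (3R,5R,6E,9E)-3-{[tert-butyl(dimethyl)silyl]oxymethyl}-10-iodo-9-(methoxycarbonyl)deca-1,6,9-trien-5-yl propanedioate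
Product: 19 tert-butyl (3R,5R,6E,9E)-3-{[tert-butyl(dimethyl)silyl]oxymethyl}-10-iodo-9-(methoxycarbonyl)deca-1,6,9-trien-5-yl 2-diazopropanedioate
Conditions: p-ABSA, Et3N, MeCN, 0 °C → rt
Reagents that add atoms: 4-acetamidobenzenesulfonyl azide, CC(=O)Nc1ccc(cc1)S(=O)(=O)N=[N+]=[N-]
Why: Regitz diazo transfer to the only doubly activated methylene in the molecule.

Step 12
Reactants: 19 tert-butyl (3R,5R,6E,9E)-3-{[tert-butyl(dimethyl)silyl]oxymethyl}-10-iodo-9-(methoxycarbonyl)deca-1,6,9-trien-5-yl 2-diazopropanedioate
Product: 20 tert-butyl (1S,4R,5S,6S)-4-[(2R)-2-{[tert-butyl(dimethyl)silyl]oxymethyl}but-3-en-1-yl]-6-[(2E)-3-iodo-2-(methoxycarbonyl)prop-2-en-1-yl]-2-oxo-3-oxabicyclo[3.1.0]hexane-1-carboxylate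
Conditions: Rh2(OAc)4 (2 mol %), CH2Cl2, 40 °C, slow addition of 19 (final 5 mM)
Reagents that add atoms: none
Why: Loss of N2 from 19 at the dirhodium centre gives an electrophilic rhodium carbene at C11 that adds to the nearest alkene in a concerted, asynchronous (2+1) cycloaddition; the closest known reaction type is the dirhodium-catalysed intramolecular cyclopropanation of allylic diazomalonates to 2-oxo-3-oxabicyclo[3.1.0]hexane-1-carboxylates. The γ-lactone closes by C7–C11 bond formation through the three-atom ester tether (carbene carbon onto the proximal alkene carbon, five-membered ring with the alkene exocyclic to it), and the cyclopropane closes in the same event by C8–C11 bond formation. C11 becomes a quaternary centre fixed by the obligatory cis fusion of the bicycle; C8 is set stereospecifically by the alkene geometry, the (E)-alkene placing C9 trans to C6 on the three-membered ring; C7 is set by the choice of alkene face, which C6 controls through the tether, because in the envelope-like transition state the C5 chain takes the pseudo-equatorial exo position and H6 points toward the forming cyclopropane, giving H6 and H7 trans. The step needs chemoselectivity for the allylic alkene and this facial selectivity. The first is secured by ring size and electronics: the five-membered lactone forms faster than the seven-membered ring that attack on the C4 vinyl group would give, the iodoenoate is too electron-poor for the electrophilic carbene, and a malonate-type carbene inserts only slowly into the unactivated C5–H bonds. The second rests on the exo preference of the C6 substituent and is the main uncertainty, because an (E)-alkene adds little allylic strain to reinforce it; slow addition at high dilution suppresses carbene dimerisation.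

Step 13
Reactants: 20 tert-butyl (1S,4R,5S,6S)-4-[(2R)-2-{[tert-butyl(dimethyl)silyl]oxymethyl}but-3-en-1-yl]-6-[(2E)-3-iodo-2-(methoxycarbonyl)prop-2-en-1-yl]-2-oxo-3-oxabicyclo[3.1.0]hexane-1-carboxylate; 21 (2R)-2-methylbutanoic acid
Product: 22 tert-butyl (4S,5R)-5-[(2R)-2-{[tert-butyl(dimethyl)silyl]oxymethyl}but-3-en-1-yl]-4-[(1R,3E)-4-iodo-3-(methoxycarbonyl)-1-{[(2R)-2-methylbutanoyl]oxy}but-3-en-1-yl]-2-oxooxolane-3-carboxylate (C3 epimers)
Conditions: 21 (2 equiv), Cs2CO3 (1 equiv), DMSO, 70 °C; aq. NH4Cl
Reagents that add atoms: none
Why: Proposed new method: the caesium carboxylate is to attack C8 of the doubly acceptor-activated cyclopropane from the side opposite C11 (SN2-type homoconjugate addition), the exocyclic C8–C11 bond being the one aligned with both carbonyl π systems, which gives the C8 ester with inversion and leaves a malonate-type caesium enolate that is protonated on work-up; the closest known reaction type is the ring opening of 2-oxo-3-oxabicyclo[3.1.0]hexane-1-carboxylates and cyclopropane-1,1-diesters at the exocyclic carbon with inversion by thiolates, azide, amines, halides and malonates, together with caesium carboxylate SN2 displacement at secondary carbon, but a carboxylate opening at an alkyl-substituted cyclopropane carbon is not established.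

Step 14
Reactants: 22 tert-butyl (4S,5R)-5-[(2R)-2-{[tert-butyl(dimethyl)silyl]oxymethyl}but-3-en-1-yl]-4-[(1R,3E)-4-iodo-3-(methoxycarbonyl)-1-{[(2R)-2-methylbutanoyl]oxy}but-3-en-1-yl]-2-oxooxolane-3-carboxylate
Product: 24 3-tert-butyl 6-methyl (3aS,4R,6E,10S,11aR)-10-{[tert-butyl(dimethyl)silyl]oxymethyl}-4-{[(2R)-2-methylbutanoyl]oxy}-2-oxo-2,3,3a,4,5,8,9,10,11,11a-decahydrocyclodeca[b]furan-3,6-dicarboxylate (C3 epimers), via B-alkyl-9-BBN borane 23 (not isolated)
Conditions: 9-BBN-H, THF, 0 °C → rt; then slow addition to PdCl2(dppf) (15 mol %), AsPh3, Cs2CO3, DMF/THF/H2O, rt → 45 °C, 1 mM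
Reagents that add atoms: none
Why: 9-BBN adds only to the monosubstituted C2=C3 alkene with boron on C2, and the B-alkyl Suzuki–Miyaura coupling then joins C2 to C1 with retention of the iodoalkene geometry, so C2 ends cis to C9 as in 27; high dilution favours ring closure over oligomerisation.

Step 15
Reactants: 24 3-tert-butyl 6-methyl (3aS,4R,6E,10S,11aR)-10-{[tert-butyl(dimethyl)silyl]oxymethyl}-4-{[(2R)-2-methylbutanoyl]oxy}-2-oxo-2,3,3a,4,5,8,9,10,11,11a-decahydrocyclodeca[b]furan-3,6-dicarboxylate
Product: 25 (3aS,4R,6E,10S,11aR)-10-(hydroxymethyl)-6-(methoxycarbonyl)-4-{[(2R)-2-methylbutanoyl]oxy}-2-oxo-2,3,3a,4,5,8,9,10,11,11a-decahydrocyclodeca[b]furan-3-carboxylic acid (C3 epimers)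
Conditions: TFA/CH2Cl2/H2O (10:10:1), 0 °C → rt; evaporate cold
Reagents that add atoms: none
Why: Acidolysis removes the tert-butyl ester as isobutene and hydrolyses the primary silyl ether, while the methyl ester, the lactone and the secondary acyloxy group are stable to TFA; the malonic half-acid is kept cold and used at once to avoid premature decarboxylation.

Step 16
Reactants: 25 (3aS,4R,6E,10S,11aR)-10-(hydroxymethyl)-6-(methoxycarbonyl)-4-{[(2R)-2-methylbutanoyl]oxy}-2-oxo-2,3,3a,4,5,8,9,10,11,11a-decahydrocyclodeca[b]furan-3-carboxylic acid
Product: 27 methyl (3aS,4R,6E,10S,11aR)-10-(hydroxymethyl)-3-methylidene-4-{[(2R)-2-methylbutanoyl]oxy}-2-oxo-2,3,3a,4,5,8,9,10,11,11a-decahydrocyclodeca[b]furan-6-carboxylate, via Mannich base 26 (not isolated)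
Conditions: aq. HCHO (37 %), Et2NH, THF, 0 °C → rt; then NaOAc, AcOH, 60 °C
Reagents that add atoms: formaldehyde, C=O
Why: Mannich reaction of the malonic half-acid with the iminium ion from formaldehyde and diethylamine, then decarboxylative elimination of the amine, is the classical route to an α-methylene-γ-lactone; C11 becomes trigonal, so its earlier configuration does not matter, and the buffered medium spares the other esters.

## Compound list

1 | (4R)-4-benzyl-1,3-oxazolidin-2-one | O=C1OC[C@@H](Cc2ccccc2)N1 | starting material
2 | but-3-enoic acid | C=CCC(=O)O | starting material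
3 | but-3-enoic pivalic anhydride | C=CCC(=O)OC(=O)C(C)(C)C | intermediate
4 | (4R)-4-benzyl-3-(but-3-enoyl)-1,3-oxazolidin-2-one | O=C1OC[C@@H](Cc2ccccc2)N1C(=O)CC=C | intermediate
5 | tert-butyl bromoacetate | BrCC(=O)OC(C)(C)C | starting material
6 | tert-butyl (3R)-3-[(4R)-4-benzyl-2-oxo-1,3-oxazolidine-3-carbonyl]pent-4-enoate | O=C1OC[C@@H](Cc2ccccc2)N1C(=O)[C@@H](C=C)CC(=O)OC(C)(C)C | intermediate
7 | tert-butyl (3R)-3-(hydroxymethyl)pent-4-enoate | OC[C@@H](C=C)CC(=O)OC(C)(C)C | intermediate
8 | tert-butyl (3R)-3-{[tert-butyl(dimethyl)silyl]oxymethyl}pent-4-enoate | CC(C)(C)[Si](C)(C)OC[C@@H](C=C)CC(=O)OC(C)(C)C | intermediate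
9 | (3R)-3-{[tert-butyl(dimethyl)silyl]oxymethyl}pent-4-enal | CC(C)(C)[Si](C)(C)OC[C@@H](C=C)CC=O | intermediate
10 | diethyl 2-(prop-2-yn-1-yl)propanedioate | CCOC(=O)C(CC#C)C(=O)OCC | starting material
11 | diethyl 2-(diiodomethyl)-2-(prop-2-yn-1-yl)propanedioate | CCOC(=O)C(CC#C)(C(I)I)C(=O)OCC | intermediate
12 | (2E)-2-(iodomethylidene)pent-4-ynoic acid | C#CC/C(C(=O)O)=C\I | intermediate
13 | methyl (2E)-2-(iodomethylidene)pent-4-ynoate | C#CC/C(C(=O)OC)=C\I | intermediate
14 | methyl (2E,4E)-5-(dicyclohexylboranyl)-2-(iodomethylidene)pent-4-enoate | C1CCCCC1B(C1CCCCC1)/C=C/C/C(C(=O)OC)=C\I | intermediate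
15 | [(1E,4E)-5-iodo-4-(methoxycarbonyl)penta-1,4-dien-1-yl](methyl)zinc | C[Zn]/C=C/C/C(C(=O)OC)=C\I | intermediate
16 | methyl (2E,4E,6R,8R)-8-{[tert-butyl(dimethyl)silyl]oxymethyl}-6-hydroxy-2-(iodomethylidene)deca-4,9-dienoate | O[C@H](C[C@H](C=C)CO[Si](C)(C)C(C)(C)C)/C=C/C/C(C(=O)OC)=C\I | intermediate
17 | 3-tert-butoxy-3-oxopropanoic acid (mono-tert-butyl malonate) | CC(C)(C)OC(=O)CC(=O)O | starting material
18 | tert-butyl (3R,5R,6E,9E)-3-{[tert-butyl(dimethyl)silyl]oxymethyl}-10-iodo-9-(methoxycarbonyl)deca-1,6,9-trien-5-yl propanedioate | CC(C)(C)OC(=O)CC(=O)O[C@H](C[C@H](C=C)CO[Si](C)(C)C(C)(C)C)/C=C/C/C(C(=O)OC)=C\I | intermediate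
19 | tert-butyl (3R,5R,6E,9E)-3-{[tert-butyl(dimethyl)silyl]oxymethyl}-10-iodo-9-(methoxycarbonyl)deca-1,6,9-trien-5-yl 2-diazopropanedioate | CC(C)(C)OC(=O)C(=[N+]=[N-])C(=O)O[C@H](C[C@H](C=C)CO[Si](C)(C)C(C)(C)C)/C=C/C/C(C(=O)OC)=C\I | intermediate
20 | tert-butyl (1S,4R,5S,6S)-4-[(2R)-2-{[tert-butyl(dimethyl)silyl]oxymethyl}but-3-en-1-yl]-6-[(2E)-3-iodo-2-(methoxycarbonyl)prop-2-en-1-yl]-2-oxo-3-oxabicyclo[3.1.0]hexane-1-carboxylate | CC(C)(C)OC(=O)[C@]12C(=O)O[C@H](C[C@H](C=C)CO[Si](C)(C)C(C)(C)C)[C@H]1[C@@H]2C/C(C(=O)OC)=C\I | intermediate
21 | (2R)-2-methylbutanoic acid | CC[C@@H](C)C(=O)O | starting material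
22 | tert-butyl (4S,5R)-5-[(2R)-2-{[tert-butyl(dimethyl)silyl]oxymethyl}but-3-en-1-yl]-4-[(1R,3E)-4-iodo-3-(methoxycarbonyl)-1-{[(2R)-2-methylbutanoyl]oxy}but-3-en-1-yl]-2-oxooxolane-3-carboxylate (C3 epimers) | CC(C)(C)OC(=O)C1C(=O)O[C@H](C[C@H](C=C)CO[Si](C)(C)C(C)(C)C)[C@H]1[C@H](OC(=O)[C@H](C)CC)C/C(C(=O)OC)=C\I | intermediate
23 | 9-BBN adduct of 22 with boron on C2 (the vinyl group of 22 as CH2CH2–B) | CC(C)(C)OC(=O)C1C(=O)O[C@H](C[C@H](CCB2C3CCCC2CCC3)CO[Si](C)(C)C(C)(C)C)[C@H]1[C@H](OC(=O)[C@H](C)CC)C/C(C(=O)OC)=C\I | intermediate
24 | 3-tert-butyl 6-methyl (3aS,4R,6E,10S,11aR)-10-{[tert-butyl(dimethyl)silyl]oxymethyl}-4-{[(2R)-2-methylbutanoyl]oxy}-2-oxo-2,3,3a,4,5,8,9,10,11,11a-decahydrocyclodeca[b]furan-3,6-dicarboxylate (C3 epimers) | CC(C)(C)OC(=O)C1C(=O)O[C@@H]2C[C@@H](CO[Si](C)(C)C(C)(C)C)CC/C=C(/C(=O)OC)C[C@@H](OC(=O)[C@H](C)CC)[C@@H]12 | intermediate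
25 | (3aS,4R,6E,10S,11aR)-10-(hydroxymethyl)-6-(methoxycarbonyl)-4-{[(2R)-2-methylbutanoyl]oxy}-2-oxo-2,3,3a,4,5,8,9,10,11,11a-decahydrocyclodeca[b]furan-3-carboxylic acid (C3 epimers) | OC(=O)C1C(=O)O[C@@H]2C[C@@H](CO)CC/C=C(/C(=O)OC)C[C@@H](OC(=O)[C@H](C)CC)[C@@H]12 | intermediate
26 | 3-[(diethylamino)methyl] derivative of 25 (Mannich base at C11) | CCN(CC)CC1(C(=O)O)C(=O)O[C@@H]2C[C@@H](CO)CC/C=C(/C(=O)OC)C[C@@H](OC(=O)[C@H](C)CC)[C@@H]12 | intermediate
27 | methyl (3aS,4R,6E,10S,11aR)-10-(hydroxymethyl)-3-methylidene-4-{[(2R)-2-methylbutanoyl]oxy}-2-oxo-2,3,3a,4,5,8,9,10,11,11a-decahydrocyclodeca[b]furan-6-carboxylate (CNP0141952.4) | C=C1C(=O)O[C@@H]2C[C@@H](CO)CC/C=C(/C(=O)OC)C[C@@H](OC(=O)[C@H](C)CC)[C@@H]12 | target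

## Step count and least certain steps

Total step count: 16. Longest linear sequence: 13 steps (steps 1–5, then 9–16); the iodoenoate branch (steps 6–8) is three steps.

**Step 13 (labelled step).** The most likely failure is slow substitution at the secondary cyclopropane carbon by a weak nucleophile. That would let addition–elimination at the iodoenoate carbon C1 or acyl attack on the lactone take over. The fallback uses known reactions only; it sets out from 16, comes back at 22 and does not pass through the cyclopropane. Matched Sharpless epoxidation of 16 (Ti(OiPr)4, D-(−)-diisopropyl tartrate, t-BuOOH, 4 Å sieves, CH2Cl2, −20 °C) should give the erythro 7,8-epoxy alcohol F1 with the epoxide oxygen on the face C8 needs. Steglich esterification with 17 gives the epoxy malonate F2. Cs2CO3 in THF/DMF then closes the lactone by 5-exo attack of the malonate carbon on C7 with inversion, leaving the C8 oxygen with retention in the hydroxy lactone F3. Acylation of F3 with 21 (DCC, DMAP) gives 22.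

**Step 12 (key step).** The most likely failure is incomplete facial selection, with part of the material cyclising with the C5 chain on the concave face (C7 and C8 both inverted relative to C6); carbene dimerisation and 1,5 insertion into C5–H are the next risks. The fallback replaces the carbene by an ionic two-stage cyclopropanation; it sets out from 18 and comes back at 20. Iodocarbocyclisation of the allyl malonate (I2, Ti(Ot-Bu)4, CuO, CH2Cl2) should add C11 and iodine anti across C7=C8 to give the iodo lactone F4, with the face chosen in a reversible iodonium step. DBU then closes the three-membered ring by displacement of iodide from C8 with inversion, which gives the same C7/C8 relation as the syn carbene addition.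

**Step 14.** The most likely failure is intermolecular coupling and protodeboronation outrunning closure of the strained ten-membered ring; α-alkenylation of the C11 enolate by the alkenylpalladium intermediate (six-membered ring) is a further risk under base. The fallback is a base-free cross-electrophile closure; it sets out from 22 and comes back at 24. Hydroboration of the vinyl group with 9-BBN and oxidation with NaBO3·4H2O gives the primary alcohol F5. I2, PPh3 and imidazole convert it into the primary iodide F6. Nickel-catalysed reductive coupling of the two carbon–iodine bonds (NiBr2(dme), 4,4'-di-tert-butyl-2,2'-bipyridine, Mn powder, DMA, high dilution) then forms C1–C2.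

**Step 9.** The most likely failure is insufficient reagent control at C6 with an α-unbranched aldehyde, or incomplete boron–zinc exchange. The fallback separates bond formation from stereocontrol. It sets out from the mixture of 16 and its C6 epimer F7 obtained when the addition is run without the amino alcohol, and comes back at 16. Dess–Martin periodinane (NaHCO3, CH2Cl2) oxidises the mixture to the (E)-enone F8. Corey–Bakshi–Shibata reduction with (S)-2-methyl-CBS-oxazaborolidine and catecholborane at −78 °C then gives 16, the alkenyl group acting as the large substituent.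

## Further compounds

F1 | step 13 | erythro 7,8-epoxide of 16: methyl (2E)-3-[(2R,3R)-3-{(1R,3R)-3-[(tert-butyldimethylsilyloxy)methyl]-1-hydroxypent-4-en-1-yl}oxiran-2-yl]-2-(iodomethylidene)propanoate | O[C@H](C[C@H](C=C)CO[Si](C)(C)C(C)(C)C)[C@H]1O[C@@H]1C/C(C(=O)OC)=C\I
F2 | step 13 | tert-butyl malonate ester of F1 at the C6 oxygen | CC(C)(C)OC(=O)CC(=O)O[C@H](C[C@H](C=C)CO[Si](C)(C)C(C)(C)C)[C@H]1O[C@@H]1C/C(C(=O)OC)=C\I
F3 | step 13 | C8 hydroxy lactone (22 with OH in place of the 2-methylbutanoyloxy group; C3 epimers) | CC(C)(C)OC(=O)C1C(=O)O[C@H](C[C@H](C=C)CO[Si](C)(C)C(C)(C)C)[C@H]1[C@H](O)C/C(C(=O)OC)=C\I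
F4 | step 12 | C8 iodo lactone (22 with iodine in place of the 2-methylbutanoyloxy group; C3 epimers) | CC(C)(C)OC(=O)C1C(=O)O[C@H](C[C@H](C=C)CO[Si](C)(C)C(C)(C)C)[C@H]1[C@H](I)C/C(C(=O)OC)=C\I
F5 | step 14 | primary alcohol from 22 (vinyl group converted into CH2CH2OH) | CC(C)(C)OC(=O)C1C(=O)O[C@H](C[C@H](CCO)CO[Si](C)(C)C(C)(C)C)[C@H]1[C@H](OC(=O)[C@H](C)CC)C/C(C(=O)OC)=C\I
F6 | step 14 | primary iodide from F5 (CH2CH2I on C4) | CC(C)(C)OC(=O)C1C(=O)O[C@H](C[C@H](CCI)CO[Si](C)(C)C(C)(C)C)[C@H]1[C@H](OC(=O)[C@H](C)CC)C/C(C(=O)OC)=C\I
F7 | step 9 | C6 epimer of 16: methyl (2E,4E,6S,8R)-8-{[tert-butyl(dimethyl)silyl]oxymethyl}-6-hydroxy-2-(iodomethylidene)deca-4,9-dienoate | O[C@@H](C[C@H](C=C)CO[Si](C)(C)C(C)(C)C)/C=C/C/C(C(=O)OC)=C\I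
F8 | step 9 | methyl (2E,4E,8R)-8-{[tert-butyl(dimethyl)silyl]oxymethyl}-2-(iodomethylidene)-6-oxodeca-4,9-dienoate | O=C(C[C@H](C=C)CO[Si](C)(C)C(C)(C)C)/C=C/C/C(C(=O)OC)=C\I
A1 | alternative 1 | ten-membered lactone with C15 carbonyl on the C1 oxygen and a vinyl group on C1 (C1 configuration left open) | C=CC1OC(=O)CC[C@H]2OC(=O)C[C@@H]2[C@H](O[Si](C)(C)C(C)(C)C)C[C@@H]1COCc1ccc(OC)cc1
A2 | alternative 1 | carbocyclic C15 acid with cis C1=C2 alkene | OC(=O)[C@H]1C/C=C\[C@@H](COCc3ccc(OC)cc3)C[C@@H](O[Si](C)(C)C(C)(C)C)[C@H]2CC(=O)O[C@@H]2C1
A3 | alternative 2 | open-chain α-iodoenoate with the C9 carboxyl as N-acyloxyphthalimide | C=C1C(=O)O[C@H](C[C@@H](CO[Si](C)(C)C(C)(C)C)CC/C=C(\I)C(=O)OC)[C@H]1[C@@H](CC(=O)ON1C(=O)c2ccccc2C1=O)OC(=O)[C@H](C)CC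
A4 | alternative 2 | 15-O-tert-butyldimethylsilyl ether of 27 | C=C1C(=O)O[C@@H]2C[C@@H](CO[Si](C)(C)C(C)(C)C)CC/C=C(/C(=O)OC)C[C@@H](OC(=O)[C@H](C)CC)[C@@H]12
A5 | alternative 3 | acyclic acrylic acid with vinyl groups on C4 and C7 | OC(=O)C(=C)[C@@H](C=C)[C@H](OC(=O)[C@H](C)CC)C/C(C(=O)OC)=C\CC[C@@H](C=C)CO[Si](C)(C)C(C)(C)C
A6 | alternative 3 | cyclodeca-1,6-diene acrylic acid | OC(=O)C(=C)[C@H]1/C=C\[C@@H](CO[Si](C)(C)C(C)(C)C)CC/C=C(/C(=O)OC)C[C@H]1OC(=O)[C@H](C)CC
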